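The plan rests on cutting the C8=C9 bond that hides behind the cis C8–C9 epoxide of the nine-membered carbocycle (C4a–C11a). Ring-closing metathesis joins the C7 vinyl and C10 allyl termini of a monocyclic δ-lactone and so creates the Z-cyclononene in one operation. It exploits the trans C4a/C11a fusion to the pyran ring, which holds both arms equatorial and gauche, and the allylic C7 carbinol, which later steers the epoxidation. The precursor is a trans-4,5-disubstituted δ-lactone triene, kept as its C7 triethylsilyl ether so that only the allyl end loads ruthenium. Afterwards the C12–C15 chain is added by aldol reaction, locked as a butenolide, reduced and closed to the bis-acetal.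

Key step: step 12

Remark: xenicane numbering is used throughout (pyran ring C1, O2, C3, C4, C4a, C11a; carbocycle C4a–C11a; side chain C12–C15). It is assumed that (S)-linalool of high enantiomeric purity and D-erythronolactone can be bought.

Step 1
Reactants: 1 2,3-dibromopropene; 2 vinylmagnesium bromide
Product: 3 2-bromopenta-1,4-diene
Conditions: CuI (5 mol %), THF, 0 °C to rt
Reagents that add atoms: none
Why: Copper-catalysed allylic substitution by a Grignard reagent, in which the allylic C–Br bond of 1 is displaced far faster than the vinylic one, so the C9–C10–C11 unit should form with its alkenyl bromide intact and without any stereocenter.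

Step 2
Reactants: 3 2-bromopenta-1,4-diene
Product: 6 potassium trifluoro(penta-1,4-dien-2-yl)borate, via Grignard reagent 4 (not isolated), via dimethyl boronate 5 (not isolated)
Conditions: Mg, THF, 35 °C; B(OMe)3, −78 °C to rt; KHF2, H2O/MeOH, rt
Reagents that add atoms: trimethyl borate, COB(OC)OC; potassium hydrogen difluoride, F.[F-].[K+]
Why: Grignard formation, borylation and fluoride exchange is the standard entry to shelf-stable potassium alkenyltrifluoroborates, and the sp2 carbon–metal bond cannot move the 1,1-disubstituted double bond.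

Step 3
Reactants: 6 potassium trifluoro(penta-1,4-dien-2-yl)borate; 7 furan-2(5H)-one
Product: 8 (R)-4-(penta-1,4-dien-2-yl)dihydrofuran-2(3H)-one
Conditions: [Rh(cod)2]PF6 (3 mol %), (R)-BINAP (3.3 mol %), toluene/H2O 10:1, 100 °C
Reagents that add atoms: none
Why: Hayashi–Miyaura asymmetric conjugate addition, in which the alkenyl–rhodium species held by (R)-BINAP inserts into one face of the butenolide and water releases the lactone, so that C11a should be set as R by catalyst control, the mirror image of the sense that (S)-BINAP shows with cyclic acceptors.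

Step 4
Reactants: 9 (S)-linalool
Product: 10 (S)-linalool triethylsilyl ether
Conditions: Et3SiOTf, 2,6-lutidine, CH2Cl2, −78 to 0 °C
Reagents that add atoms: triethylsilyl trifluoromethanesulfonate, CC[Si](CC)(CC)OS(=O)(=O)C(F)(F)F
Why: Silyl triflate silylation is strong enough for the tertiary allylic alcohol and non-acidic enough not to ionise it, so the C7 stereocenter of the chiral pool (S) is carried on unchanged.

Step 5
Reactants: 10 (S)-linalool triethylsilyl ether
Product: 12 (S)-4-methyl-4-(triethylsilyloxy)hex-5-enoic acid, via aldehyde 11 (not isolated)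
Conditions: O3 (1.0 equiv, Sudan red 7B endpoint), CH2Cl2/MeOH, −78 °C; Me2S; crude, then NaClO2, NaH2PO4, 2-methylbut-2-ene, t-BuOH/H2O, 0 °C to rt
Reagents that add atoms: ozone, [O-][O+]=O; sodium chlorite, [Na+].[O-]Cl=O
Why: Chemoselective ozonolysis followed by Pinnick oxidation, since ozone attacks the electron-rich trisubstituted alkene much faster than the vinyl group that is shielded and deactivated by the silyloxy quaternary carbon, and buffered chlorite oxidises only the aldehyde.

Step 6
Reactants: 12 (S)-4-methyl-4-(triethylsilyloxy)hex-5-enoic acid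
Product: 14 (S)-5-iodo-3-methyl-3-(triethylsilyloxy)pent-1-ene, via Barton ester 13 (not isolated)
Conditions: N-hydroxypyridine-2-thione, DCC, CH2Cl2, 0 °C, dark; CHI3, hν (tungsten lamp), rt
Reagents that add atoms: iodoform, IC(I)I
Why: Barton decarboxylative iodination removes the one surplus carbon of linalool, because the primary C5 radical abstracts iodine from CHI3 faster than it can reach the vinyl group, for which only slow 4-exo or 5-endo modes exist.

Step 7
Reactants: 8 (R)-4-(penta-1,4-dien-2-yl)dihydrofuran-2(3H)-one; 14 (S)-5-iodo-3-methyl-3-(triethylsilyloxy)pent-1-ene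
Product: 16 (3S,4R)-3-[(S)-3-methyl-3-(triethylsilyloxy)pent-4-en-1-yl]-4-(penta-1,4-dien-2-yl)dihydrofuran-2(3H)-one, via lithium enolate 15 (not isolated)
Conditions: LiN(i-Pr)2, THF, −78 °C; DMPU, 14, −78 to −20 °C
Reagents that add atoms: none
Why: Lactone enolate alkylation (SN2), in which the primary iodide approaches the flat enolate anti to the C11a dienyl group, so that C4a should be set trans to C11a by substrate control.

Step 8
Reactants: 16 trans-disubstituted γ-lactone
Product: 17 γ-lactol of 16 (anomers)
Conditions: i-Bu2AlH (1.1 equiv), CH2Cl2, −78 °C; aq KNaC4H4O6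
Reagents that add atoms: none
Why: Partial reduction of a lactone with i-Bu2AlH stops at the aluminium lactolate at low temperature and leaves alkenes and the silyl ether alone.

Step 9
Reactants: 17 γ-lactol
Product: 18 hydroxy enol ether HOC1H2–C11aH(dienyl)–C4aH(side chain)–C4H=C3H–OMe (E/Z mixture)
Conditions: MeOCH2PPh3Cl, KN(SiMe3)2, THF, 0 °C to rt
Reagents that add atoms: (methoxymethyl)triphenylphosphonium chloride, COC[P+](c1ccccc1)(c1ccccc1)c1ccccc1.[Cl-]
Why: Wittig methoxymethylenation of the open hydroxy aldehyde form brings in C3, and the reactive non-stabilised ylide should consume the aldehyde faster than C4a can epimerise.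

Step 10
Reactants: 18 hydroxy enol ether
Product: 19 δ-lactol (anomers)
Conditions: AcOH/THF/H2O 4:2:1, 40 °C
Reagents that add atoms: water, O
Why: Acid-catalysed enol ether hydrolysis, in which protonation at C4 gives the C3 oxocarbenium ion that water and the C1 hydroxyl turn into the six-membered lactol, under conditions that the hindered tertiary silyl ether is expected to outlast.

Step 11
Reactants: 19 δ-lactol
Product: 20 (4R,5R)-4-[(S)-3-methyl-3-(triethylsilyloxy)pent-4-en-1-yl]-5-(penta-1,4-dien-2-yl)tetrahydro-2H-pyran-2-one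
Conditions: TEMPO (10 mol %), PhI(OAc)2, CH2Cl2, rt
Reagents that add atoms: none
Why: Oxoammonium (TEMPO) oxidation of a lactol to the lactone is mild, chromium-free and blind to the three alkenes, which avoids oxidative transposition at the C7 allylic position.

Step 12
Reactants: 20 trans-δ-lactone triene, C7 triethylsilyl ether
Product: 21 (4aR,7S,11aR,Z)-7-methyl-11-methylene-7-(triethylsilyloxy)-4,4a,5,6,7,10,11,11a-octahydrocyclonona[c]pyran-3(1H)-one
Conditions: second-generation Grubbs catalyst RuCl2(=CHPh)(PCy3)(H2IMes) (10 mol %, slow addition), 1,4-benzoquinone (20 mol %), toluene (0.5 mM), 80 °C, Ar sparge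
Reagents that add atoms: none
Why: Ring-closing olefin metathesis by the Chauvin mechanism: the ruthenium benzylidene exchanges with the unhindered C9=CH2 terminus of the allyl group, the C9 alkylidene adds to the C7 vinyl group in a [2+2] sense, and the ruthenacyclobutane cycloreverts to the C8=C9 olefin and Ru=CH2, which carries the chain with loss of ethene. The closest known reaction type is diene ring-closing metathesis to nine-membered carbocycles that are preorganised by a fused ring. The one ring formed, the carbocycle C4a–C5–C6–C7–C8–C9–C10–C11–C11a, closes between the two terminal CH2= groups, and from a C9 alkylidene the only other intramolecular partner, the C11 methylene, would demand a cyclopropene and therefore stays silent. No stereocenter is created, and the Z geometry follows from ring size, since an E olefin in a nine-membered ring that also holds the sp2 C11 is clearly more strained. Site selectivity is needed against a C8 alkylidene, which could close a cycloheptene (C8, C7, C6, C5, C4a, C11a, C11) onto the C11 methylene, and keeping O7 as its triethylsilyl ether secures it, because a vinyl group beside a silyloxy quaternary carbon takes up ruthenium only sluggishly and so acts merely as the acceptor. The trans C4a/C11a relationship places both arms equatorial and gauche on the lactone chair, high dilution with ethene removal disfavours oligomers, and 1,4-benzoquinone suppresses hydride-induced migration of the skipped diene.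

Step 13
Reactants: 22 D-erythronolactone
Product: 23 (2R,3R)-4-methylpentane-1,2,3,4-tetraol
Conditions: MeMgBr (6 equiv), THF, 0 °C to rt; solid NH4Cl, MeOH, filtration
Reagents that add atoms: methylmagnesium bromide, C[Mg]Br
Why: Double Grignard addition to the lactone carbonyl builds the C15 dimethyl carbinol, while C13 and C14 (erythro, both R) come untouched from the chiral pool and the extra reagent only deprotonates the hydroxyls.

Step 14
Reactants: 23 (2R,3R)-4-methylpentane-1,2,3,4-tetraol
Product: 24 (2R,3R)-4-methyl-1,2-bis(triethylsilyloxy)pentane-3,4-diol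
Conditions: Et3SiCl (2.05 equiv), imidazole, CH2Cl2/DMF, −20 to 0 °C
Reagents that add atoms: chlorotriethylsilane, CC[Si](Cl)(CC)CC
Why: Sterically controlled silylation, in which the primary C12 hydroxyl and the less hindered secondary C13 hydroxyl should react before the C14 hydroxyl, which sits next to the C15 quaternary carbon, and before the tertiary C15 hydroxyl.

Step 15
Reactants: 24 1,2-bis(triethylsilyl) ether
Product: 25 (2R,3R)-3,4-bis(tert-butyldimethylsilyloxy)-4-methyl-1,2-bis(triethylsilyloxy)pentane
Conditions: t-BuMe2SiOTf (3 equiv), 2,6-lutidine, CH2Cl2, 0 °C to rt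
Reagents that add atoms: tert-butyldimethylsilyl trifluoromethanesulfonate, CC(C)(C)[Si](C)(C)OS(=O)(=O)C(F)(F)F
Why: Silyl triflate silylation caps even the hindered secondary and tertiary hydroxyls and so marks O14 and O15 with a group that is orthogonal to the triethylsilyl group on O13.

Step 16
Reactants: 25 fully silylated tetraol
Product: 26 (2S,3R)-3,4-bis(tert-butyldimethylsilyloxy)-4-methyl-2-(triethylsilyloxy)pentanal
Conditions: (COCl)2, DMSO, CH2Cl2, −78 to −35 °C; Et3N, −78 °C to rt
Reagents that add atoms: none
Why: Swern oxidation applied directly to a primary triethylsilyl ether, in which the activated sulfonium species attacks only the least hindered silyl ether oxygen, so C12 becomes the aldehyde while the secondary and hindered silyl ethers and the C13 center stay in place.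

Step 17
Reactants: 21 lactone-fused cyclononene; 26 side-chain aldehyde
Product: 28 aldol adduct, 21 bearing at C4 the group C12H(OH)–C13H(OSiEt3)–C14H(OSiMe2t-Bu)–C15Me2(OSiMe2t-Bu) (mixture at C4 and C12), via lithium enolate 27 (not isolated)
Conditions: LiN(i-Pr)2, THF, −78 °C; 26; AcOH quench at −78 °C
Reagents that add atoms: none
Why: Lithium enolate aldol addition forms the C4–C12 bond, and the two new centers at C4 and C12 need no control because both are erased in step 19.

Step 18
Reactants: 28 aldol adduct
Product: 30 γ-lactone C3(=O)–O–C13 with free hydroxyls at C1, C7 and C12, via δ-lactone triol 29 (not isolated)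
Conditions: HF·pyridine, pyridine, THF, 0 °C to rt; aq NaHCO3; DBU (10 mol %), CH2Cl2, 0 °C
Reagents that add atoms: none
Why: Selective fluoride desilylation followed by translactonisation, in which buffered HF cleaves the two triethylsilyl ethers (O13, O7) but not the hindered tert-butyldimethylsilyl ethers and the freed C13 hydroxyl transacylates onto C3 because a γ-lactone is favoured over the δ-lactone, which ties O13 to C3 before the C4=C12 bond exists, whereas direct dehydration of 28 would be expected to give mainly the E-alkylidene lactone whose O13 cannot reach C3.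

Step 19
Reactants: 30 γ-lactone triol
Product: 32 butenolide (C4=C12 in the ring) with C1 acetate and free C7 hydroxyl, via diacetate 31 (not isolated)
Conditions: Ac2O (2.5 equiv), Et3N, DMAP (cat.), CH2Cl2, 0 °C; DBU (1.5 equiv), 0 °C, short time
Reagents that add atoms: acetic anhydride, CC(=O)OC(C)=O
Why: Acetylation and E1cB elimination of the β-acetoxy lactone, in which the five-membered ring forces the C4=C12 olefin to hold C13 cis to C3, short contact with DBU limits deprotonation at C13, and the tertiary C7 hydroxyl is not expected to acylate (any C7 acetate would fall off in step 20).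

Step 20
Reactants: 32 butenolide acetate
Product: 34 tricyclic bis-acetal triene (3S,4aS,7S,11aR,13R,14R; C8=C9 Z) with free C7 hydroxyl and O14, O15 silylated, via lactol 33 (not isolated)
Conditions: i-Bu2AlH (6 equiv), CH2Cl2, −78 °C; aq KNaC4H4O6; PPTS (5 mol %), 4 Å MS, CH2Cl2, 0 °C, short time
Reagents that add atoms: none
Why: Partial reduction of the butenolide with reductive loss of the acetate, then acid-catalysed intramolecular acetalisation, in which the C1 hydroxyl adds to the allylic C3 oxocarbenium ion and C3 is set by substrate control, since only the epimer with H3 cis to H4a lets the pyran keep the C4a–C5 and C11a–C11 bonds equatorial, while the silyl groups keep O14 and O15 from closing bridged acetals.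

Step 21
Reactants: 34 bis-acetal triene
Product: 35 8R,9R cis-epoxide of 34
Conditions: VO(acac)2 (5 mol %), t-BuOOH (1.5 equiv, decane), CH2Cl2, 0 °C
Reagents that add atoms: tert-butyl hydroperoxide, CC(C)(C)OO
Why: Vanadium-catalysed hydroxyl-directed epoxidation, in which the vanadate ester of the C7 hydroxyl delivers oxygen to the face of the Z C8=C9 olefin syn to that hydroxyl and so sets C8 and C9, while the C11 methylene and the electron-poor C4=C12 olefin have no free hydroxyl to guide the reagent, and an undirected peracid would be expected to attack the outer, opposite face.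

Step 22
Reactants: 35 bis-silylated epoxide
Product: 36 target CNP0281409.2
Conditions: n-Bu4NF (5 equiv), THF, 0 °C to rt
Reagents that add atoms: none
Why: Fluoride desilylation under non-acidic conditions spares the bis-acetal and the epoxide, the vicinal silyl ethers should leave in turn by fluoride attack at O14 and silyl migration from O15, and the cis arrangement of the C7 hydroxyl and the epoxide oxygen on the ring disfavours the backside geometry of a Payne rearrangement.

Compound list
1 | 2,3-dibromopropene | C=C(Br)CBr | starting material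
2 | vinylmagnesium bromide | C=C[Mg]Br | starting material
3 | 2-bromopenta-1,4-diene | C=CCC(Br)=C | intermediate
4 | (penta-1,4-dien-2-yl)magnesium bromide | C=CCC(=C)[Mg]Br | intermediate
5 | dimethyl (penta-1,4-dien-2-yl)boronate | C=CCC(=C)B(OC)OC | intermediate
6 | potassium trifluoro(penta-1,4-dien-2-yl)borate | [K+].C=CCC(=C)[B-](F)(F)F | intermediate
7 | furan-2(5H)-one | O=C1C=CCO1 | starting material
8 | (R)-4-(penta-1,4-dien-2-yl)dihydrofuran-2(3H)-one | O=C1C[C@H](C(=C)CC=C)CO1 | intermediate
9 | (S)-linalool | C=C[C@@](C)(O)CCC=C(C)C | starting material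
10 | (S)-linalool triethylsilyl ether | C=C[C@@](C)(O[Si](CC)(CC)CC)CCC=C(C)C | intermediate
11 | (S)-4-methyl-4-(triethylsilyloxy)hex-5-enal | C=C[C@@](C)(O[Si](CC)(CC)CC)CCC=O | intermediate
12 | (S)-4-methyl-4-(triethylsilyloxy)hex-5-enoic acid | C=C[C@@](C)(O[Si](CC)(CC)CC)CCC(=O)O | intermediate
13 | 2-thioxopyridin-1(2H)-yl ester of 12 (Barton ester) | C=C[C@@](C)(O[Si](CC)(CC)CC)CCC(=O)On1ccccc1=S | intermediate
14 | (S)-5-iodo-3-methyl-3-(triethylsilyloxy)pent-1-ene | C=C[C@@](C)(O[Si](CC)(CC)CC)CCI | intermediate
15 | lithium enolate of 8 | [Li]OC1=C[C@H](C(=C)CC=C)CO1 | intermediate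
16 | (3S,4R)-3-[(S)-3-methyl-3-(triethylsilyloxy)pent-4-en-1-yl]-4-(penta-1,4-dien-2-yl)dihydrofuran-2(3H)-one | O=C1[C@@H](CC[C@](C)(O[Si](CC)(CC)CC)C=C)[C@H](C(=C)CC=C)CO1 | intermediate
17 | γ-lactol of 16, anomers, other centers as in 16 | OC1[C@@H](CC[C@](C)(O[Si](CC)(CC)CC)C=C)[C@H](C(=C)CC=C)CO1 | intermediate
18 | hydroxy methyl enol ether (C3=C4 E/Z mixture), C4a, C7, C11a as in 16 | COC=C[C@@H](CC[C@](C)(O[Si](CC)(CC)CC)C=C)[C@H](C(=C)CC=C)CO | intermediate
19 | δ-lactol, anomers at C3, other centers as in 20 | OC1C[C@@H](CC[C@](C)(O[Si](CC)(CC)CC)C=C)[C@H](C(=C)CC=C)CO1 | intermediate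
20 | (4R,5R)-4-[(S)-3-methyl-3-(triethylsilyloxy)pent-4-en-1-yl]-5-(penta-1,4-dien-2-yl)tetrahydro-2H-pyran-2-one (metathesis precursor) | O=C1C[C@@H](CC[C@](C)(O[Si](CC)(CC)CC)C=C)[C@H](C(=C)CC=C)CO1 | intermediate
21 | (4aR,7S,11aR,Z)-7-methyl-11-methylene-7-(triethylsilyloxy)-4,4a,5,6,7,10,11,11a-octahydrocyclonona[c]pyran-3(1H)-one (metathesis product) | O=C1C[C@H]2CC[C@](C)(O[Si](CC)(CC)CC)/C=C\CC(=C)[C@@H]2CO1 | intermediate
22 | D-erythronolactone, (3R,4R)-3,4-dihydroxydihydrofuran-2(3H)-one | O=C1OC[C@@H](O)[C@H]1O | starting material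
23 | (2R,3R)-4-methylpentane-1,2,3,4-tetraol | OC[C@@H](O)[C@@H](O)C(C)(C)O | intermediate
24 | (2R,3R)-4-methyl-1,2-bis(triethylsilyloxy)pentane-3,4-diol | CC[Si](CC)(CC)OC[C@@H](O[Si](CC)(CC)CC)[C@@H](O)C(C)(C)O | intermediate
25 | (2R,3R)-3,4-bis(tert-butyldimethylsilyloxy)-4-methyl-1,2-bis(triethylsilyloxy)pentane | CC[Si](CC)(CC)OC[C@@H](O[Si](CC)(CC)CC)[C@@H](O[Si](C)(C)C(C)(C)C)C(C)(C)O[Si](C)(C)C(C)(C)C | intermediate
26 | (2S,3R)-3,4-bis(tert-butyldimethylsilyloxy)-4-methyl-2-(triethylsilyloxy)pentanal | O=C[C@@H](O[Si](CC)(CC)CC)[C@@H](O[Si](C)(C)C(C)(C)C)C(C)(C)O[Si](C)(C)C(C)(C)C | intermediate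
27 | lithium enolate of 21 | [Li]OC1=C[C@H]2CC[C@](C)(O[Si](CC)(CC)CC)/C=C\CC(=C)[C@@H]2CO1 | intermediate
28 | aldol adduct of 21 and 26 (mixture at C4 and C12; C13, C14 as in 26) | O=C1C(C(O)[C@@H](O[Si](CC)(CC)CC)[C@@H](O[Si](C)(C)C(C)(C)C)C(C)(C)O[Si](C)(C)C(C)(C)C)[C@H]2CC[C@](C)(O[Si](CC)(CC)CC)/C=C\CC(=C)[C@@H]2CO1 | intermediate
29 | δ-lactone triol (free hydroxyls at C7, C12, C13) | O=C1C(C(O)[C@@H](O)[C@@H](O[Si](C)(C)C(C)(C)C)C(C)(C)O[Si](C)(C)C(C)(C)C)[C@H]2CC[C@](C)(O)/C=C\CC(=C)[C@@H]2CO1 | intermediate
30 | γ-lactone (C3–O–C13) with free hydroxyls at C1, C7, C12 (mixture at C4 and C12) | O=C1O[C@@H]([C@@H](O[Si](C)(C)C(C)(C)C)C(C)(C)O[Si](C)(C)C(C)(C)C)C(O)C1[C@H]2CC[C@](C)(O)/C=C\CC(=C)[C@@H]2CO | intermediate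
31 | C1,C12-diacetate of 30 | O=C1O[C@@H]([C@@H](O[Si](C)(C)C(C)(C)C)C(C)(C)O[Si](C)(C)C(C)(C)C)C(OC(C)=O)C1[C@H]2CC[C@](C)(O)/C=C\CC(=C)[C@@H]2COC(C)=O | intermediate
32 | butenolide (C4=C12 endocyclic, C13 R) with C1 acetate and free C7 hydroxyl | O=C1O[C@@H]([C@@H](O[Si](C)(C)C(C)(C)C)C(C)(C)O[Si](C)(C)C(C)(C)C)C=C1[C@H]2CC[C@](C)(O)/C=C\CC(=C)[C@@H]2COC(C)=O | intermediate
33 | 2,5-dihydrofuran-2-ol (C3 lactol, anomers) with free C1 and C7 hydroxyls | OC1O[C@@H]([C@@H](O[Si](C)(C)C(C)(C)C)C(C)(C)O[Si](C)(C)C(C)(C)C)C=C1[C@H]2CC[C@](C)(O)/C=C\CC(=C)[C@@H]2CO | intermediate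
34 | tricyclic bis-acetal triene (3S,4aS,7S,11aR,13R,14R; C8=C9 Z), O14 and O15 as tert-butyldimethylsilyl ethers | C=C1C/C=C\[C@@](C)(O)CC[C@@H]2C3=C[C@H]([C@@H](O[Si](C)(C)C(C)(C)C)C(C)(C)O[Si](C)(C)C(C)(C)C)O[C@@H]3OC[C@@H]12 | intermediate
35 | (8R,9R)-cis-epoxide of 34, epoxide oxygen syn to the C7 hydroxyl | C=C1C[C@H]2O[C@H]2[C@@](C)(O)CC[C@@H]2C3=C[C@H]([C@@H](O[Si](C)(C)C(C)(C)C)C(C)(C)O[Si](C)(C)C(C)(C)C)O[C@@H]3OC[C@@H]12 | intermediate
36 | CNP0281409.2 (3S,4aS,7S,8R,9R,11aR,13R,14R) | C=C1C[C@H]2O[C@H]2[C@@](C)(O)CC[C@@H]2C3=C[C@H]([C@@H](O)C(C)(C)O)O[C@@H]3OC[C@@H]12 | target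

Total step count: 22. Longest linear sequence: 15 steps (from 9 through steps 4–12 and 17–22; the branch from 1 through steps 1–3, 7–12 and 17–22 is equally long).

Steps most likely to fail

Step 12. Closure onto the vinyl group beside the silyloxy quaternary carbon may be too slow. Oligomerisation through the allyl terminus, or hydride-induced migration of the skipped diene, would then take over. The fallback is a hydroxyl-assisted closure on a different substrate. Starting from 20, n-Bu4NF in THF frees the tertiary alcohol and gives the carbinol triene F1. Its smaller allylic hydroxyl can hydrogen-bond to a chloride ligand of the catalyst. F1 is closed with RuCl2(=CH-2-(i-PrO)C6H4)(H2IMes) in dilute refluxing CH2Cl2 to the free cyclononenol F2. Et3SiOTf with 2,6-lutidine then brings the route back at 21.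

Step 20. Loss of the C13 proton from the allylic C3 oxocarbenium ion (aromatisation of the dihydrofuran) may compete with capture by the C1 hydroxyl, during the acid treatment or already on work-up of the lactol. The fallback is an acid-free closure by anomeric O-alkylation, the reaction type that turns 6-O-sulfonyl pyranoses into 1,6-anhydro sugars. Starting from 30, TsCl in pyridine at 0 °C sulfonylates only the primary C1 hydroxyl and gives the primary tosylate F3. Ac2O with DMAP gives the C12 acetate F4, and DBU eliminates it to the butenolide tosylate F5. i-Bu2AlH at −78 °C gives the lactol tosylate F6. Its lactolate, formed with Cs2CO3 in MeCN, displaces the tosylate in a 6-exo-tet closure and rejoins the route at 34.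

Step 3. Slow transmetalation and protodeboronation of the hindered 1,1-disubstituted alkenylborate, or weak facial discrimination on the small butenolide, may leave too little or too impure material. The fallback is a racemic addition followed by classical resolution. Starting from 3 (by way of Grignard reagent 4) and 7, CuBr·SMe2-catalysed conjugate addition at −78 °C gives the racemic lactone F7. AlMe3-mediated ring opening with (S)-1-phenylethylamine gives the (3R)-hydroxy amide F8 and the (3S)-hydroxy amide F9, which are separated by crystallisation or chromatography. Warm dilute H2SO4 in dioxane relactonises F8 and returns to the route at 8.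

Further compounds
F1 | step 12 | (4R,5R)-4-[(S)-3-hydroxy-3-methylpent-4-en-1-yl]-5-(penta-1,4-dien-2-yl)tetrahydro-2H-pyran-2-one | O=C1C[C@@H](CC[C@](C)(O)C=C)[C@H](C(=C)CC=C)CO1
F2 | step 12 | (4aR,7S,11aR,Z)-7-hydroxy-7-methyl-11-methylene-4,4a,5,6,7,10,11,11a-octahydrocyclonona[c]pyran-3(1H)-one | O=C1C[C@H]2CC[C@](C)(O)/C=C\CC(=C)[C@@H]2CO1
F3 | step 20 | C1 tosylate of 30 | O=C1O[C@@H]([C@@H](O[Si](C)(C)C(C)(C)C)C(C)(C)O[Si](C)(C)C(C)(C)C)C(O)C1[C@H]2CC[C@](C)(O)/C=C\CC(=C)[C@@H]2COS(=O)(=O)c1ccc(C)cc1
F4 | step 20 | C12 acetate of F3 | O=C1O[C@@H]([C@@H](O[Si](C)(C)C(C)(C)C)C(C)(C)O[Si](C)(C)C(C)(C)C)C(OC(C)=O)C1[C@H]2CC[C@](C)(O)/C=C\CC(=C)[C@@H]2COS(=O)(=O)c1ccc(C)cc1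
F5 | step 20 | butenolide with C1 tosylate | O=C1O[C@@H]([C@@H](O[Si](C)(C)C(C)(C)C)C(C)(C)O[Si](C)(C)C(C)(C)C)C=C1[C@H]2CC[C@](C)(O)/C=C\CC(=C)[C@@H]2COS(=O)(=O)c1ccc(C)cc1
F6 | step 20 | C3 lactol with C1 tosylate (anomers) | OC1O[C@@H]([C@@H](O[Si](C)(C)C(C)(C)C)C(C)(C)O[Si](C)(C)C(C)(C)C)C=C1[C@H]2CC[C@](C)(O)/C=C\CC(=C)[C@@H]2COS(=O)(=O)c1ccc(C)cc1
F7 | step 3 | racemic 4-(penta-1,4-dien-2-yl)dihydrofuran-2(3H)-one | O=C1CC(C(=C)CC=C)CO1
F8 | step 3 | (R)-3-(hydroxymethyl)-4-methylidene-N-[(S)-1-phenylethyl]hept-6-enamide | O=C(C[C@H](C(=C)CC=C)CO)N[C@@H](C)c1ccccc1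
F9 | step 3 | (S)-3-(hydroxymethyl)-4-methylidene-N-[(S)-1-phenylethyl]hept-6-enamide | O=C(C[C@@H](C(=C)CC=C)CO)N[C@@H](C)c1ccccc1
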